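**Retrosynthetic overview**

- The route rests on C4a of ring A. It lies ortho to O1 and para to the C7 oxygen, the most electron-rich carbon of a resorcinol diether. The C4 ketone (bond C4–C4a) is therefore made last, and this closes the pyranone ring C, the only ring built; rings A and B are bought as arenes.
- Cutting C4–C4a gives (S)-2-aryl-3-[3-(benzyloxy)phenoxy]propanoic acid. Its Cα–CH2O bond goes back to an Evans arylacetyl imide and an aryloxymethyl chloride, so C3 (S) is set before ring closure.
- The ring-B arylacetic acid comes from 2,3,4-trihydroxybenzaldehyde: 4-O-prenylation, Claisen rearrangement (1,1-dimethylallyl at C5'), O-methylation, one-carbon homologation.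
- Three benzyl ethers are carried to the end and cleaved with BCl3/pentamethylbenzene, which should leave the vinyl group and the methyl ether.

Key step: step 12

Abbreviation used in names: Ar = 2,3-bis(benzyloxy)-4-methoxy-5-(2-methylbut-3-en-2-yl)phenyl.

Assumption: chloromethyl ether 17 is stable enough to be concentrated and used crude, as simple aryloxymethyl chlorides are.

**Route**

Step 1
Reactants: 1 2,3,4-trihydroxybenzaldehyde; 2 1-bromo-3-methylbut-2-ene
Product: 3 2,3-dihydroxy-4-[(3-methylbut-2-en-1-yl)oxy]benzaldehyde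
Conditions: NaHCO3, DMF, 40 °C
Reagents that add atoms: none
Why: Williamson etherification; the 4-OH (para to CHO) is the most acidic and the 2-OH is tied up in a hydrogen bond to the aldehyde, so a weak base should form and alkylate the 4-phenoxide selectively.

Step 2
Reactants: 3 2,3-dihydroxy-4-[(3-methylbut-2-en-1-yl)oxy]benzaldehyde
Product: 4 2,3-bis(benzyloxy)-4-[(3-methylbut-2-en-1-yl)oxy]benzaldehyde
Conditions: BnBr, K2CO3, DMF, 50 °C
Reagents that add atoms: benzyl bromide, BrCc1ccccc1
Why: Williamson benzylation of both remaining phenols; the prenyl ether and the aldehyde are inert to carbonate.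

Step 3
Reactants: 4 2,3-bis(benzyloxy)-4-[(3-methylbut-2-en-1-yl)oxy]benzaldehyde
Product: 6 2,3-bis(benzyloxy)-4-hydroxy-5-(2-methylbut-3-en-2-yl)benzaldehyde, via Claisen dienone 5 (not isolated)
Conditions: EtOH/H2O 4:1, 130 °C, sealed tube
Reagents that add atoms: none
Why: Aromatic Claisen rearrangement ([3,3]) of the aryl prenyl ether delivers the allyl unit with inversion (1,1-dimethylallyl) to C5, the only ortho carbon that bears hydrogen and can tautomerise to the phenol; water acceleration should keep the temperature below that at which the o-(1,1-dimethylallyl)phenol reacts further.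

Step 4
Reactants: 6 2,3-bis(benzyloxy)-4-hydroxy-5-(2-methylbut-3-en-2-yl)benzaldehyde
Product: 7 2,3-bis(benzyloxy)-4-methoxy-5-(2-methylbut-3-en-2-yl)benzaldehyde
Conditions: MeI, K2CO3, DMF, rt to 40 °C
Reagents that add atoms: iodomethane, CI
Why: Williamson O-methylation of a hindered but acidic phenol (para to CHO); capping this oxygen also removes any later path for cyclisation onto the vinyl group.

Step 5
Reactants: 7 2,3-bis(benzyloxy)-4-methoxy-5-(2-methylbut-3-en-2-yl)benzaldehyde
Product: 9 2-Ar-acetonitrile, via N-formyl tosyl enamine 8 (not isolated)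
Conditions: TosMIC, t-BuOK, DME, −50 to −20 °C; then MeOH, reflux
Reagents that add atoms: p-toluenesulfonylmethyl isocyanide (TosMIC), [C-]#[N+]CS(=O)(=O)c1ccc(C)cc1
Why: van Leusen reductive cyanation; the TosMIC anion adds to the aldehyde, the oxazoline opens to the N-formyl enamine, and methanolysis expels sulfinate to give the nitrile with one more carbon.

Step 6
Reactants: 9 2-Ar-acetonitrile
Product: 11 2-Ar-acetic acid, via arylacetamide 10 (not isolated)
Conditions: KOH, EtOH/H2O, reflux; then aq. HCl, 0 °C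
Reagents that add atoms: water, O; potassium hydroxide, [K+].[OH-]
Why: Basic nitrile hydrolysis through the primary amide; benzyl ethers, the aryl methyl ether and the vinyl group (no allylic hydrogen, so no isomerisation) are stable to hot hydroxide.

Step 7
Reactants: 11 2-Ar-acetic acid; 12 (R)-4-benzyl-1,3-oxazolidin-2-one
Product: 14 (4R)-4-benzyl-3-(2-Ar-acetyl)-1,3-oxazolidin-2-one, via mixed pivalic anhydride 13 (not isolated)
Conditions: PivCl, Et3N, THF, −20 to 0 °C; then LiCl, 12, rt
Reagents that add atoms: none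
Why: N-acylation of the oxazolidinone by a mixed pivalic anhydride under LiCl/Et3N activation; the nucleophile attacks the less hindered arylacetyl carbonyl.

Step 8
Reactants: 15 3-(benzyloxy)phenol
Product: 16 1-(benzyloxy)-3-[(methylsulfanyl)methoxy]benzene
Conditions: NaH, DMF, 0 °C; ClCH2SMe, NaI (cat.), 0 °C to rt
Reagents that add atoms: chloromethyl methyl sulfide, CSCCl
Why: Williamson O-alkylation of the sodium phenoxide gives the O,S-acetal (methylthiomethyl ether).

Step 9
Reactants: 16 1-(benzyloxy)-3-[(methylsulfanyl)methoxy]benzene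
Product: 17 1-(benzyloxy)-3-(chloromethoxy)benzene
Conditions: SO2Cl2 (1.0 equiv), CH2Cl2, −78 to 0 °C; volatiles removed in vacuo, used crude
Reagents that add atoms: sulfuryl chloride, O=S(=O)(Cl)Cl
Why: S-chlorination of the O,S-acetal and fragmentation of the chlorosulfonium ion give the α-chloro ether; with one equivalent at low temperature, chlorination at sulfur should outrun chlorination of the ring.

Step 10
Reactants: 14 (4R)-4-benzyl-3-(2-Ar-acetyl)-1,3-oxazolidin-2-one; 17 1-(benzyloxy)-3-(chloromethoxy)benzene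
Product: 19 (4R)-4-benzyl-3-{(2S)-2-Ar-3-[3-(benzyloxy)phenoxy]propanoyl}-1,3-oxazolidin-2-one, via chlorotitanium Z-enolate 18 (not isolated)
Conditions: TiCl4, i-Pr2NEt, CH2Cl2, 0 °C; then 17 (1.5–2 equiv), 0 °C
Reagents that add atoms: none
Why: Evans asymmetric alkylation of a chelated chlorotitanium Z-enolate with an α-chloro ether, the reaction type of the benzyloxymethylation with BOMCl; the electrophile approaches the enolate face away from the C4 benzyl group of the (R)-auxiliary, which sets the α-carbon (later C3) as S.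

Step 11
Reactants: 19 (4R)-4-benzyl-3-{(2S)-2-Ar-3-[3-(benzyloxy)phenoxy]propanoyl}-1,3-oxazolidin-2-one
Product: 21 (2S)-2-Ar-3-[3-(benzyloxy)phenoxy]propanoic acid, via peroxy acid 20 (not isolated)
Conditions: LiOH, H2O2, THF/H2O, 0 °C; then aq. Na2SO3; HCl to pH 2–3
Reagents that add atoms: hydrogen peroxide, OO
Why: Evans hydroperoxide cleavage; LiOOH attacks the exocyclic imide carbonyl, the peroxy acid is reduced by sulfite, and the weakly basic, cold conditions together with the allylic strain that disfavours α-deprotonation of the imide should prevent epimerisation and β-elimination of the aryloxide.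

Step 12
Reactants: 21 (2S)-2-Ar-3-[3-(benzyloxy)phenoxy]propanoic acid
Product: 23 (3S)-7-(benzyloxy)-3-Ar-chroman-4-one, via mixed trifluoroacetic anhydride 22 (not isolated)
Conditions: (CF3CO)2O (2.5 equiv), CH2Cl2 (0.02 M), 0 °C to rt
Reagents that add atoms: none
Why: Trifluoroacetic anhydride converts the acid into mixed anhydride 22, which the trifluoroacetic acid formed alongside ionises to an acylium equivalent; this attacks the aryloxy ring at the carbon ortho to the ether oxygen and para to the benzyloxy group, and the Wheland intermediate loses a proton to give the ketone. The closest known reaction type is the intramolecular Friedel–Crafts acylation (cycloacylation) of 3-aryloxypropanoic acids to chroman-4-ones, including 2-aryl acids that give isoflavanones. The pyranone ring is closed as a six-membered ring by attack of the arene carbon on the tethered acyl carbon, 6-exo with respect to the acyl C=O, forming C4–C4a. No stereocentre is formed; C3 comes unchanged from the Evans alkylation and is kept by base-free activation (no ketene) and by a cold, short reaction, which the doubly oxygen-activated ring permits. The regioselectivity needed is attack para to the benzyloxy group and not at the carbon between the two oxygens, which is flanked on both sides and therefore sterically disfavoured. On ring B the only free carbon (C6') could close only a four-membered ring and the vinyl group only a seven- or eight-membered one, so neither should compete.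

Step 13
Reactants: 23 (3S)-7-(benzyloxy)-3-Ar-chroman-4-one
Product: 24 (3S)-3-[2,3-dihydroxy-4-methoxy-5-(2-methylbut-3-en-2-yl)phenyl]-7-hydroxychroman-4-one
Conditions: BCl3 (1 M in CH2Cl2, 6–7 equiv), C6HMe5 (10 equiv), CH2Cl2, −78 °C; CHCl3/MeOH quench at −78 °C
Reagents that add atoms: none
Why: Boron trichloride cleavage of aryl benzyl ethers with pentamethylbenzene as a non-basic benzyl cation scavenger; at −78 °C the methyl ether and the monosubstituted alkene should not be attacked, and the absence of base should leave C3 untouched.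

**Compound list**

1 | 2,3,4-trihydroxybenzaldehyde | O=Cc1ccc(O)c(O)c1O | starting material
2 | 1-bromo-3-methylbut-2-ene | CC(C)=CCBr | starting material
3 | 2,3-dihydroxy-4-[(3-methylbut-2-en-1-yl)oxy]benzaldehyde | CC(C)=CCOc1ccc(C=O)c(O)c1O | intermediate
4 | 2,3-bis(benzyloxy)-4-[(3-methylbut-2-en-1-yl)oxy]benzaldehyde | CC(C)=CCOc1ccc(C=O)c(OCc2ccccc2)c1OCc1ccccc1 | intermediate
5 | Claisen dienone: keto tautomer of 6, carbonyl at the former C4, sp3 C5 bearing H and the 2-methylbut-3-en-2-yl group (racemic) | C=CC(C)(C)C1C=C(C=O)C(OCc2ccccc2)=C(OCc2ccccc2)C1=O | intermediate (not isolated)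
6 | 2,3-bis(benzyloxy)-4-hydroxy-5-(2-methylbut-3-en-2-yl)benzaldehyde | C=CC(C)(C)c1cc(C=O)c(OCc2ccccc2)c(OCc2ccccc2)c1O | intermediate
7 | 2,3-bis(benzyloxy)-4-methoxy-5-(2-methylbut-3-en-2-yl)benzaldehyde | C=CC(C)(C)c1cc(C=O)c(OCc2ccccc2)c(OCc2ccccc2)c1OC | intermediate
8 | N-[2-Ar-1-(4-methylbenzenesulfonyl)ethenyl]formamide | C=CC(C)(C)c1cc(C=C(NC=O)S(=O)(=O)c2ccc(C)cc2)c(OCc2ccccc2)c(OCc2ccccc2)c1OC | intermediate (not isolated)
9 | 2-Ar-acetonitrile | C=CC(C)(C)c1cc(CC#N)c(OCc2ccccc2)c(OCc2ccccc2)c1OC | intermediate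
10 | 2-Ar-acetamide | C=CC(C)(C)c1cc(CC(N)=O)c(OCc2ccccc2)c(OCc2ccccc2)c1OC | intermediate (not isolated)
11 | 2-Ar-acetic acid | C=CC(C)(C)c1cc(CC(=O)O)c(OCc2ccccc2)c(OCc2ccccc2)c1OC | intermediate
12 | (R)-4-benzyl-1,3-oxazolidin-2-one | O=C1N[C@H](Cc2ccccc2)CO1 | starting material
13 | 2-Ar-acetic pivalic anhydride | C=CC(C)(C)c1cc(CC(=O)OC(=O)C(C)(C)C)c(OCc2ccccc2)c(OCc2ccccc2)c1OC | intermediate (not isolated)
14 | (4R)-4-benzyl-3-(2-Ar-acetyl)-1,3-oxazolidin-2-one | C=CC(C)(C)c1cc(CC(=O)N2[C@H](Cc3ccccc3)COC2=O)c(OCc2ccccc2)c(OCc2ccccc2)c1OC | intermediate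
15 | 3-(benzyloxy)phenol | Oc1cccc(OCc2ccccc2)c1 | starting material
16 | 1-(benzyloxy)-3-[(methylsulfanyl)methoxy]benzene | CSCOc1cccc(OCc2ccccc2)c1 | intermediate
17 | 1-(benzyloxy)-3-(chloromethoxy)benzene | ClCOc1cccc(OCc2ccccc2)c1 | intermediate
18 | trichlorotitanium (Z)-enolate of 14 (O–Ti cis to Ar) | C=CC(C)(C)c1cc(/C=C(\O[Ti](Cl)(Cl)Cl)N2[C@H](Cc3ccccc3)COC2=O)c(OCc2ccccc2)c(OCc2ccccc2)c1OC | intermediate (not isolated)
19 | (4R)-4-benzyl-3-{(2S)-2-Ar-3-[3-(benzyloxy)phenoxy]propanoyl}-1,3-oxazolidin-2-one | C=CC(C)(C)c1cc([C@@H](COc2cccc(OCc3ccccc3)c2)C(=O)N2[C@H](Cc3ccccc3)COC2=O)c(OCc2ccccc2)c(OCc2ccccc2)c1OC | intermediate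
20 | (2S)-2-Ar-3-[3-(benzyloxy)phenoxy]propaneperoxoic acid | C=CC(C)(C)c1cc([C@@H](COc2cccc(OCc3ccccc3)c2)C(=O)OO)c(OCc2ccccc2)c(OCc2ccccc2)c1OC | intermediate (not isolated)
21 | (2S)-2-Ar-3-[3-(benzyloxy)phenoxy]propanoic acid | C=CC(C)(C)c1cc([C@@H](COc2cccc(OCc3ccccc3)c2)C(=O)O)c(OCc2ccccc2)c(OCc2ccccc2)c1OC | intermediate
22 | (2S)-2-Ar-3-[3-(benzyloxy)phenoxy]propanoic trifluoroacetic anhydride | C=CC(C)(C)c1cc([C@@H](COc2cccc(OCc3ccccc3)c2)C(=O)OC(=O)C(F)(F)F)c(OCc2ccccc2)c(OCc2ccccc2)c1OC | intermediate (not isolated)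
23 | (3S)-7-(benzyloxy)-3-Ar-chroman-4-one | C=CC(C)(C)c1cc([C@H]2COc3cc(OCc4ccccc4)ccc3C2=O)c(OCc2ccccc2)c(OCc2ccccc2)c1OC | intermediate
24 | (3S)-3-[2,3-dihydroxy-4-methoxy-5-(2-methylbut-3-en-2-yl)phenyl]-7-hydroxychroman-4-one | C=CC(C)(C)c1cc([C@H]2COc3cc(O)ccc3C2=O)c(O)c(O)c1OC | target

**Step count**

Total: 13 steps. Longest linear sequence: 11 steps (steps 1–7 and 10–13); steps 8 and 9 make the electrophile.

**Steps most likely to fail**

Step 12 (ring closure). Enolisation of the mixed anhydride or of the α-aryl ketone in the acidic medium may erode the configuration at C3, and part of the acylation may go to the carbon between the two oxygens. The fallback closes the same bond by a Parham cycloacylation, in which an aryllithium attacks an amide; no acid is present and a bromine fixes the ring carbon. It sets out from imide 14 and comes back at 23.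
- Purchased 5-(benzyloxy)-2-bromophenol F1 is taken through the operations of steps 8 and 9 (NaH, ClCH2SMe; then SO2Cl2) to 4-(benzyloxy)-1-bromo-2-[(methylsulfanyl)methoxy]benzene F2 and 4-(benzyloxy)-1-bromo-2-(chloromethoxy)benzene F3.
- The titanium enolate of 14 is alkylated with F3 as in step 10 to (4R)-4-benzyl-3-{(2S)-2-Ar-3-[5-(benzyloxy)-2-bromophenoxy]propanoyl}-1,3-oxazolidin-2-one F4.
- LiOOH cleavage as in step 11 gives (2S)-2-Ar-3-[5-(benzyloxy)-2-bromophenoxy]propanoic acid F5.
- EDC/HOBt coupling with N,O-dimethylhydroxylamine gives (2S)-2-Ar-3-[5-(benzyloxy)-2-bromophenoxy]-N-methoxy-N-methylpropanamide F6.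
- t-BuLi (2 equiv) in THF at −100 °C effects bromine–lithium exchange; the aryllithium adds to the amide carbonyl, and the chelated tetrahedral intermediate should give 23 on cold acidic work-up.

Step 10 (aryloxymethylation). Titanium may ionise the aryloxymethyl chloride so that its electron-rich ring is alkylated by a second molecule, or the enolate may be alkylated on oxygen. The fallback introduces the carbon as formaldehyde and makes the aryl ether afterwards. It sets out from imide 14 and comes back at 19.
- The titanium enolate of 14 (TiCl4, i-Pr2NEt, CH2Cl2, 0 °C) is treated with s-trioxane and a second equivalent of TiCl4 (Evans hydroxymethylation, same facial control) to give (4R)-4-benzyl-3-[(2S)-2-Ar-3-hydroxypropanoyl]-1,3-oxazolidin-2-one F7.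
- Mitsunobu etherification of F7 with phenol 15 (PPh3, DIAD, toluene, 0 °C) should give 19. It is run cold because elimination to the 2-arylacryloyl imide would destroy the stereocentre.

Step 3 (Claisen rearrangement). The freed o-(1,1-dimethylallyl)phenol may react further at the rearrangement temperature (abnormal Claisen shift, addition of the OH to the alkene), or the prenyl group may be lost. The fallback attaches the 1,1-dimethylallyl group by γ-selective cross-coupling, which needs no free phenol. It sets out from 1 and comes back at 7.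
- Borate-directed 4-O-methylation of 1 (borax, NaOH, Me2SO4, H2O) gives 2,3-dihydroxy-4-methoxybenzaldehyde F8.
- BnBr/K2CO3 in DMF gives 2,3-bis(benzyloxy)-4-methoxybenzaldehyde F9.
- NBS in MeCN should brominate C5 (ortho to OMe, para to the 2-benzyloxy group, meta to CHO) to 2,3-bis(benzyloxy)-5-bromo-4-methoxybenzaldehyde F10.
- Pd-catalysed Suzuki–Miyaura coupling of F10 with prenylboronic acid pinacol ester (CC(C)=CCB1OC(C)(C)C(C)(C)O1), using a biarylphosphine ligand chosen for γ-selectivity (K3PO4, THF/H2O), should give 7.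

**Further compounds**

F1 | step 12 | 5-(benzyloxy)-2-bromophenol (purchased) | Oc1cc(OCc2ccccc2)ccc1Br
F2 | step 12 | 4-(benzyloxy)-1-bromo-2-[(methylsulfanyl)methoxy]benzene | CSCOc1cc(OCc2ccccc2)ccc1Br
F3 | step 12 | 4-(benzyloxy)-1-bromo-2-(chloromethoxy)benzene | ClCOc1cc(OCc2ccccc2)ccc1Br
F4 | step 12 | (4R)-4-benzyl-3-{(2S)-2-Ar-3-[5-(benzyloxy)-2-bromophenoxy]propanoyl}-1,3-oxazolidin-2-one | C=CC(C)(C)c1cc([C@@H](COc2cc(OCc3ccccc3)ccc2Br)C(=O)N2[C@H](Cc3ccccc3)COC2=O)c(OCc2ccccc2)c(OCc2ccccc2)c1OC
F5 | step 12 | (2S)-2-Ar-3-[5-(benzyloxy)-2-bromophenoxy]propanoic acid | C=CC(C)(C)c1cc([C@@H](COc2cc(OCc3ccccc3)ccc2Br)C(=O)O)c(OCc2ccccc2)c(OCc2ccccc2)c1OC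
F6 | step 12 | (2S)-2-Ar-3-[5-(benzyloxy)-2-bromophenoxy]-N-methoxy-N-methylpropanamide | C=CC(C)(C)c1cc([C@@H](COc2cc(OCc3ccccc3)ccc2Br)C(=O)N(C)OC)c(OCc2ccccc2)c(OCc2ccccc2)c1OC
F7 | step 10 | (4R)-4-benzyl-3-[(2S)-2-Ar-3-hydroxypropanoyl]-1,3-oxazolidin-2-one | C=CC(C)(C)c1cc([C@@H](CO)C(=O)N2[C@H](Cc3ccccc3)COC2=O)c(OCc2ccccc2)c(OCc2ccccc2)c1OC
F8 | step 3 | 2,3-dihydroxy-4-methoxybenzaldehyde | COc1ccc(C=O)c(O)c1O
F9 | step 3 | 2,3-bis(benzyloxy)-4-methoxybenzaldehyde | COc1ccc(C=O)c(OCc2ccccc2)c1OCc1ccccc1
F10 | step 3 | 2,3-bis(benzyloxy)-5-bromo-4-methoxybenzaldehyde | COc1c(Br)cc(C=O)c(OCc2ccccc2)c1OCc1ccccc1
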